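**Retrosynthetic overview**
- The tetronic acid ring is closed last, by Dieckmann cyclisation of an (E)-α-propanoyloxy enoate. That enoate comes from a Still–Gennari-type olefination of an (S)-α-methyl aldehyde, which fixes the exocyclic E-geometry.
- The aldehyde chain is cut at the bond next to the 1,1-disubstituted alkene carbon: B-alkyl Suzuki coupling of (S)-2-methylpent-4-en-1-ol (Evans allylation) with a 2-chloroalkene.
- Key disconnection: the C(sp3)–C(sp2) bond between the β-carbon of the furyl ketone and the trisubstituted alkene carbon. 1-(Furan-3-yl)cyclopropanol serves as a ketone homoenolate and is coupled with an (E)-alkenyl iodide, with retention of geometry; the ketone arrives unprotected.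
- The (E)-chloro-iodo-diene linchpin comes from but-2-yne and 2,3-dichloropropene, then hydrozirconation–iodination.
- Ring order: the furan is bought; the cyclopropane is made first and opened in the key step; the tetronic acid ring is formed in the final step.

Assumption: the SMILES is taken literally, i.e. (S) at the methyl-bearing carbon, E at the chain C=C, and E at the exocyclic enol-lactone C=C (alkyl chain trans to the ring oxygen).

**Route**

Step 1
Reactants: 1 ethyl furan-3-carboxylate
Product: 2 1-(furan-3-yl)cyclopropan-1-ol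
Conditions: EtMgBr (2.5 equiv), Ti(OiPr)4 (20 mol %), THF, 0 °C → rt; then H2O
Reagents that add atoms: ethylmagnesium bromide, CC[Mg]Br
Why: Kulinkovich cyclopropanation, in which the titanacyclopropane formed from EtMgBr/Ti(OiPr)4 adds twice to the ester carbonyl, a reaction that works well for aromatic esters; no stereocentre is formed.

Step 2
Reactants: 3 but-2-yne; 4 2,3-dichloroprop-1-ene
Product: 6 2-chlorohept-1-en-5-yne, via but-2-yn-1-yllithium 5 (not isolated)
Conditions: n-BuLi (1.0 equiv), TMEDA, THF, −78 → 0 °C (3 in excess); then 4, −78 °C → rt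
Reagents that add atoms: none
Why: Propargylic lithiation of but-2-yne followed by SN2 alkylation at the allylic chloride; the vinylic C–Cl is inert, and SN2 and SN2' attack give the same 2-chloroallyl product.

Step 3
Reactants: 6 2-chlorohept-1-en-5-yne
Product: 8 (5E)-2-chloro-6-iodohepta-1,5-diene, via alkenylzirconocene chloride 7 (not isolated)
Conditions: Cp2Zr(H)Cl (1.5 equiv), THF, rt → 40 °C; then I2, 0 °C
Reagents that add atoms: iodine, II
Why: Hydrozirconation–iodination: syn Zr–H addition with equilibration places Zr on the less hindered, methyl-bearing alkyne carbon (about 9:1 expected; the minor regioisomer is removed after step 4), and iodinolysis with retention gives the E-iodide with iodine trans to the chain.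

Step 4
Reactants: 2 1-(furan-3-yl)cyclopropan-1-ol; 8 (5E)-2-chloro-6-iodohepta-1,5-diene
Product: 9 (4E)-8-chloro-1-(furan-3-yl)-4-methylnona-4,8-dien-1-one
Conditions: Pd(OAc)2 (5 mol %), XPhos (10 mol %), Cs2CO3 (1.5 equiv), toluene, 50 °C (2 in 1.2 equiv)
Reagents that add atoms: none
Why: Proposed new method: Pd(0) inserts into the C(sp2)–I bond only (C–Cl is untouched at 50 °C), the caesium cyclopropoxide binds Pd and strain-driven β-carbon elimination gives the β-palladated ketone (a Pd homoenolate), and the bulky biarylphosphine makes C(sp3)–C(sp2) reductive elimination faster than β-hydride elimination, with the alkenyl geometry retained so the E-trisubstituted alkene is set here; the closest known reactions are the Pd-catalysed ring-opening cross-coupling of cyclopropanols with aryl halides and the coupling of siloxycyclopropane-derived ketone homoenolates with aryl and alkenyl triflates.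

Step 5
Reactants: 10 (4R)-4-benzyl-3-propanoyl-1,3-oxazolidin-2-one; 11 3-iodoprop-1-ene (allyl iodide)
Product: 13 (4R)-4-benzyl-3-[(2S)-2-methylpent-4-enoyl]-1,3-oxazolidin-2-one, via sodium Z-enolate 12 (not isolated)
Conditions: NaHMDS, THF, −78 °C; then 11, −78 → −45 °C
Reagents that add atoms: none
Why: Evans asymmetric alkylation, in which the chelated Z-enolate is allylated on the face opposite the benzyl group, so the (R)-auxiliary gives the (2S)-methyl stereocentre (dr typically ≥ 95:5).

Step 6
Reactants: 13 (4R)-4-benzyl-3-[(2S)-2-methylpent-4-enoyl]-1,3-oxazolidin-2-one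
Product: 14 (2S)-2-methylpent-4-en-1-ol
Conditions: LiBH4, Et2O, H2O (1 equiv), 0 °C
Reagents that add atoms: none
Why: Reductive cleavage of the N-acyl oxazolidinone with LiBH4 gives the primary alcohol without touching the α-stereocentre, and the auxiliary is recovered.

Step 7
Reactants: 14 (2S)-2-methylpent-4-en-1-ol; 9 (4E)-8-chloro-1-(furan-3-yl)-4-methylnona-4,8-dien-1-one
Product: 16 (4E,12S)-1-(furan-3-yl)-13-hydroxy-4,12-dimethyl-8-methylidenetridec-4-en-1-one, via bis-boryl adduct 15 (not isolated)
Conditions: 9-BBN (2.1 equiv), THF, 0 °C → rt; then aq K3PO4, 9, Pd(OAc)2 (3 mol %), SPhos (6 mol %), THF/H2O, 60 °C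
Reagents that add atoms: none
Why: B-alkyl Suzuki–Miyaura coupling: one equivalent of 9-BBN is consumed by the O–H, the second hydroborates the terminal alkene anti-Markovnikov, aqueous base destroys residual B–H before the ketone is added, and the SPhos–Pd catalyst couples the alkylborane with the 2-chloroalkene to form the 1,1-disubstituted alkene; the stereocentre is not involved.

Step 8
Reactants: 16 (4E,12S)-1-(furan-3-yl)-13-hydroxy-4,12-dimethyl-8-methylidenetridec-4-en-1-one
Product: 17 (2S,9E)-13-(furan-3-yl)-2,10-dimethyl-6-methylidene-13-oxotridec-9-enal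
Conditions: Dess–Martin periodinane, CH2Cl2, 0 °C → rt
Reagents that add atoms: none
Why: Dess–Martin oxidation is neutral and does not epimerise α-methyl aldehydes, and it leaves the furan, the ketone and the alkenes alone.

Step 9
Reactants: 18 bis(2,2,2-trifluoroethyl) phosphite; 19 methyl 2-oxoacetate (methyl glyoxylate)
Product: 21 methyl 2-[bis(2,2,2-trifluoroethoxy)phosphoryl]-2-(propanoyloxy)acetate, via hydroxyphosphonate 20 (not isolated)
Conditions: Et3N (5 mol %), CH2Cl2, 0 °C; then (EtCO)2O, pyridine, DMAP (cat.), 0 °C → rt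
Reagents that add atoms: propanoic anhydride, CCC(=O)OC(=O)CC
Why: Pudovik addition of the H-phosphonate to the glyoxylate aldehyde, then O-acylation in the same flask under weakly basic conditions that avoid phosphonate-to-phosphate rearrangement; the new centre is racemic and is destroyed in step 10.

Step 10
Reactants: 21 methyl 2-[bis(2,2,2-trifluoroethoxy)phosphoryl]-2-(propanoyloxy)acetate; 17 (2S,9E)-13-(furan-3-yl)-2,10-dimethyl-6-methylidene-13-oxotridec-9-enal
Product: 23 methyl (2E,4S,11E)-15-(furan-3-yl)-4,12-dimethyl-8-methylidene-15-oxo-2-(propanoyloxy)pentadeca-2,11-dienoate, via potassium phosphonate anion 22 (not isolated)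
Conditions: KHMDS, 18-crown-6, THF, −78 °C; then 17, −78 °C
Reagents that add atoms: none
Why: Proposed new method: with electron-poor trifluoroethyl phosphonates the kinetic adduct collapses faster than it equilibrates, which places the aldehyde substituent cis to the ester, as established for the α-alkyl (Still–Gennari) and α-bromo bis(trifluoroethyl)phosphonoacetates; here that means the chain is trans to the acyloxy oxygen (E-enol ester); the preformed, weakly basic anion reacts only with the aldehyde and does not epimerise C4; the closest known reactions are the Still–Gennari olefination and Horner–Wadsworth–Emmons reactions of α-acyloxy phosphonoacetates.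

Step 11
Reactants: 23 methyl (2E,4S,11E)-15-(furan-3-yl)-4,12-dimethyl-8-methylidene-15-oxo-2-(propanoyloxy)pentadeca-2,11-dienoate
Product: 24 (5E)-5-[(2S,9E)-13-(furan-3-yl)-2,10-dimethyl-6-methylidene-13-oxotridec-9-en-1-ylidene]-4-hydroxy-3-methylfuran-2(5H)-one (CNP0018618.1)
Conditions: LiHMDS (3.3 equiv), THF, −78 → −30 °C, dark; then cold 1 M HCl
Reagents that add atoms: none
Why: Dieckmann (intramolecular Claisen) cyclisation of the propanoate enolate onto the neighbouring methyl ester closes the 3-methyltetronic acid ring with the enol-ester geometry carried over unchanged, as known for α-acyloxy acrylates giving 5-ylidene tetronic acids; the ketone is carried as its lithium enolate and returns on work-up.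

**Compound list**
1 | ethyl furan-3-carboxylate | CCOC(=O)c1ccoc1 | starting material
2 | 1-(furan-3-yl)cyclopropan-1-ol | OC1(CC1)c1ccoc1 | intermediate
3 | but-2-yne | CC#CC | starting material
4 | 2,3-dichloroprop-1-ene | C=C(Cl)CCl | starting material
5 | but-2-yn-1-yllithium | [Li]CC#CC | intermediate (not isolated)
6 | 2-chlorohept-1-en-5-yne | C=C(Cl)CCC#CC | intermediate
7 | chlorobis(cyclopentadienyl)[(2E)-6-chlorohepta-2,6-dien-2-yl]zirconium (Cp drawn η1) | C=C(Cl)CC/C=C(\C)[Zr](Cl)(C1C=CC=C1)C1C=CC=C1 | intermediate (not isolated)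
8 | (5E)-2-chloro-6-iodohepta-1,5-diene | C=C(Cl)CC/C=C(\C)I | intermediate
9 | (4E)-8-chloro-1-(furan-3-yl)-4-methylnona-4,8-dien-1-one | C=C(Cl)CC/C=C(\C)CCC(=O)c1ccoc1 | intermediate
10 | (4R)-4-benzyl-3-propanoyl-1,3-oxazolidin-2-one | CCC(=O)N1[C@H](Cc2ccccc2)COC1=O | starting material
11 | 3-iodoprop-1-ene (allyl iodide) | C=CCI | starting material
12 | sodium (Z)-enolate of 10 | C/C=C(\[O-])N1[C@H](Cc2ccccc2)COC1=O.[Na+] | intermediate (not isolated)
13 | (4R)-4-benzyl-3-[(2S)-2-methylpent-4-enoyl]-1,3-oxazolidin-2-one | C=CC[C@H](C)C(=O)N1[C@H](Cc2ccccc2)COC1=O | intermediate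
14 | (2S)-2-methylpent-4-en-1-ol | C=CC[C@H](C)CO | intermediate
15 | 9-[(4S)-5-(9-borabicyclo[3.3.1]nonan-9-yloxy)-4-methylpentyl]-9-borabicyclo[3.3.1]nonane | B1(CCC[C@H](C)COB2C3CCCC2CCC3)C2CCCC1CCC2 | intermediate (not isolated)
16 | (4E,12S)-1-(furan-3-yl)-13-hydroxy-4,12-dimethyl-8-methylidenetridec-4-en-1-one | C=C(CC/C=C(\C)CCC(=O)c1ccoc1)CCC[C@H](C)CO | intermediate
17 | (2S,9E)-13-(furan-3-yl)-2,10-dimethyl-6-methylidene-13-oxotridec-9-enal | C=C(CC/C=C(\C)CCC(=O)c1ccoc1)CCC[C@H](C)C=O | intermediate
18 | bis(2,2,2-trifluoroethyl) phosphite | O=[PH](OCC(F)(F)F)OCC(F)(F)F | starting material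
19 | methyl 2-oxoacetate (methyl glyoxylate) | COC(=O)C=O | starting material
20 | methyl 2-[bis(2,2,2-trifluoroethoxy)phosphoryl]-2-hydroxyacetate | COC(=O)C(O)P(=O)(OCC(F)(F)F)OCC(F)(F)F | intermediate (not isolated)
21 | methyl 2-[bis(2,2,2-trifluoroethoxy)phosphoryl]-2-(propanoyloxy)acetate (racemic) | CCC(=O)OC(C(=O)OC)P(=O)(OCC(F)(F)F)OCC(F)(F)F | intermediate
22 | potassium salt of the carbanion of 21 | CCC(=O)O[C-](C(=O)OC)P(=O)(OCC(F)(F)F)OCC(F)(F)F.[K+] | intermediate (not isolated)
23 | methyl (2E,4S,11E)-15-(furan-3-yl)-4,12-dimethyl-8-methylidene-15-oxo-2-(propanoyloxy)pentadeca-2,11-dienoate | C=C(CC/C=C(\C)CCC(=O)c1ccoc1)CCC[C@H](C)/C=C(/OC(=O)CC)C(=O)OC | intermediate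
24 | (5E)-5-[(2S,9E)-13-(furan-3-yl)-2,10-dimethyl-6-methylidene-13-oxotridec-9-en-1-ylidene]-4-hydroxy-3-methylfuran-2(5H)-one | C=C(CC/C=C(\C)CCC(=O)c1ccoc1)CCC[C@H](C)/C=C1/OC(=O)C(C)=C1O | target

**Step count and risk**

Total: 11 steps. Longest linear sequence: 7 steps (2, 3, 4, 7, 8, 10, 11, from but-2-yne).

The three steps most likely to fail are 4, 10 and 11.

Step 4 (homoenolate alkenylation). The risks are β-hydride elimination to the vinyl ketone and simple protonation to the ethyl ketone. The fallback makes the same bond with normal polarity and sets out from 8. Furan-3-carbaldehyde and vinylmagnesium bromide give 1-(furan-3-yl)prop-2-en-1-ol F1. Its 9-BBN adduct (2.1 equiv 9-BBN) is coupled with 8 at the C–I bond only (Pd(dppf)Cl2, Cs2CO3, DMF/H2O, rt) to give (4E)-8-chloro-1-(furan-3-yl)-4-methylnona-4,8-dien-1-ol F2. MnO2 oxidation of this furyl carbinol comes back to the route at 9.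

Step 10 (olefination geometry). The risks are a poor E:Z ratio and acyl migration in the phosphonate anion. The fallback sets out from 17 and fixes the geometry with the known E-selective α-bromo reagent. Methyl 2-[bis(2,2,2-trifluoroethoxy)phosphoryl]-2-bromoacetate (t-BuOK, 18-crown-6, THF, −78 °C) gives methyl (2E,4S,11E)-2-bromo-15-(furan-3-yl)-4,12-dimethyl-8-methylidene-15-oxopentadeca-2,11-dienoate F3, with the chain cis to the ester. A copper-catalysed C–O coupling with caesium propanoate (CuI, 1,10-phenanthroline, toluene, 80 °C, retention of geometry) comes back to the route at 23.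

Step 11 (Dieckmann closure). The risks are interference from the ketone enolate, ketene loss from the enol ester, and E→Z drift of the product. The fallback sets out from 17, brings the ring in preformed and corrects the geometry at the end. Aldol addition of 5-lithio-4-methoxy-3-methylfuran-2(5H)-one (LDA, THF, −78 °C) gives 5-[(2S,9E)-13-(furan-3-yl)-1-hydroxy-2,10-dimethyl-6-methylidene-13-oxotridec-9-en-1-yl]-4-methoxy-3-methylfuran-2(5H)-one F4. MsCl/Et3N then DBU gives (5Z)-5-[(2S,9E)-13-(furan-3-yl)-2,10-dimethyl-6-methylidene-13-oxotridec-9-en-1-ylidene]-4-methoxy-3-methylfuran-2(5H)-one F5. LiCl in DMF removes the O-methyl group to give (5Z)-5-[(2S,9E)-13-(furan-3-yl)-2,10-dimethyl-6-methylidene-13-oxotridec-9-en-1-ylidene]-4-hydroxy-3-methylfuran-2(5H)-one F6. Irradiation at 350 nm gives an E/Z mixture; the E-isomer is separated by HPLC and the Z-isomer recycled, which comes back to the route at 24. This fallback is not stereoselective at the last stage and is the weaker option.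

Further compounds
F1 | step 4 | 1-(furan-3-yl)prop-2-en-1-ol | C=CC(O)c1ccoc1
F2 | step 4 | (4E)-8-chloro-1-(furan-3-yl)-4-methylnona-4,8-dien-1-ol | C=C(Cl)CC/C=C(\C)CCC(O)c1ccoc1
F3 | step 10 | methyl (2E,4S,11E)-2-bromo-15-(furan-3-yl)-4,12-dimethyl-8-methylidene-15-oxopentadeca-2,11-dienoate | C=C(CC/C=C(\C)CCC(=O)c1ccoc1)CCC[C@H](C)/C=C(/Br)C(=O)OC
F4 | step 11 | 5-[(2S,9E)-13-(furan-3-yl)-1-hydroxy-2,10-dimethyl-6-methylidene-13-oxotridec-9-en-1-yl]-4-methoxy-3-methylfuran-2(5H)-one | C=C(CC/C=C(\C)CCC(=O)c1ccoc1)CCC[C@H](C)C(O)C1OC(=O)C(C)=C1OC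
F5 | step 11 | (5Z)-5-[(2S,9E)-13-(furan-3-yl)-2,10-dimethyl-6-methylidene-13-oxotridec-9-en-1-ylidene]-4-methoxy-3-methylfuran-2(5H)-one | C=C(CC/C=C(\C)CCC(=O)c1ccoc1)CCC[C@H](C)/C=C1\OC(=O)C(C)=C1OC
F6 | step 11 | (5Z)-5-[(2S,9E)-13-(furan-3-yl)-2,10-dimethyl-6-methylidene-13-oxotridec-9-en-1-ylidene]-4-hydroxy-3-methylfuran-2(5H)-one | C=C(CC/C=C(\C)CCC(=O)c1ccoc1)CCC[C@H](C)/C=C1\OC(=O)C(C)=C1O
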